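Which way of adding the same charge ends with the most rings?

| flask | first end groups | second end groups | temperature | remark | time |
|---|---|---|---|---|---|
| blue | 0.027 M | 0.027 M | 65 °C | run made earlier |  |
| teal | 0.018 M | 0.027 M | 76 °C | run made earlier |  |
| violet | 0.041 M | 0.027 M | 65 °C | run made earlier |  |
| red | 0.027 M | 0.013 M | 76 °C | run made earlier |  |
| spring | 0.027 M | 0.0270 M (fed, over 12 h) |  | the addition at 50 °C, then warmed to 70 °C; the feed brings no volume worth counting | 20 h |
| dusk | 0.027 M | 0.0270 M (in portions, 5, over 12 h) | 70 °C | first portion at the start, last at 12 h | 20 h |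
| midnight | 0.027 M | 0.0270 M | 70 °C | everything together at the start | 20 h |
| summer | 0.027 M (fed, over 12 h) | 0.0270 M | 70 °C | all else is in the flask from the start; the feed brings no volume worth counting | 20 h |

| run | time / h | rings / % | links / % | first end groups / % |
|---|---|---|---|---|
| blue | 3.00 | 0 | 51 | 47 |
| blue | 6.00 | 1 | 64 | 31 |
| blue | 10.0 | 6 | 73 | 22 |
| blue | 12.0 | 2 | 74 | 18 |
| teal | 6.00 | 3 | 78 | 9 |
| teal | 12.0 | 4 | 81 | 1 |
| teal | 20.0 | 6 | 69 | 2 |
| teal | 25.0 | 3 | 63 | 0 |
| violet | 6.00 | 0 | 54 | 47 |
| violet | 12.0 | 4 | 55 | 35 |
| violet | 20.0 | 4 | 55 | 31 |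
| violet | 25.0 | 5 | 55 | 36 |
| red | 3.00 | 6 | 33 | 64 |
| red | 8.00 | 11 | 34 | 55 |
| red | 15.0 | 5 | 26 | 50 |
| red | 25.0 | 10 | 18 | 55 |

(scatter of a reading: 2 percentage points)

* the flask that comes out highest in amount of rings, in percent of the first end groups charged, or "all alike" when all lie within 1.5 percentage points (spring / dusk / midnight / summer / all alike)
* rings at the end, in percent of the first end groups charged, spring
* rings at the end, in percent of the first end groups charged, dusk
* rings at the end, in percent of the first end groups charged, midnight
* rings at the end, in percent of the first end groups charged, summer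

- what is said of links includes crystals
- crystals is a solid; its amount is given per volume of the solution
- what was read earlier has a scatter of 2 percentage points, one standard deviation
- on the list of suspects stand: first end groups + second end groups -> links; first end groups + second end groups -> rings; crystals <-> links; links -> over-reaction product

Ann holds that rings are a fixed cut (selectivity) of whatever reacts, so the flask with the smallest fraction left wins. Equal charges c leave 1/(1+kct) of the first end groups. The blue run's 18 % at 12.0 h gives k = 14.1 M⁻¹ h⁻¹. The red run's 64 % at 3.00 h, reckoned for unequal charges, gives 22.2 M⁻¹ h⁻¹. Interpolating the logarithm gives 17.3 M⁻¹ h⁻¹ at 70 °C. So midnight keeps 9.67 %, and she names midnight.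

Ben objects that at 76 °C the red run's cut by 8.00 h is 24.4 %, larger than the teal run's 4.04 % by 12.0 h. His rule is that rings tick with the first end groups standing, while second end groups are present: rings = r × exposure, where exposure is the area under the fraction left against time. Areas under the readings give r = 0.0202 h⁻¹ from the red run and 0.00582 h⁻¹ from the violet run. So the ring clock at 70 °C, the rate of rings per hour of exposure, reads 0.0103 h⁻¹.

For midnight the exposure is ln(1+kct)/(kc) = 5.00 h, so 5.15 % rings. Count each dusk portion as reacting at once: the steps of the fraction left give a floor of 6.00 h, so at least 6.18 % rings, more than midnight. Ben names dusk.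

The forecast, on his side, says dusk, with 3.5 % for spring, 7.5 % for dusk, 5.5 % for midnight and 3 % for summer. Its ground is different: “Ring share looks roughly proportional to first-end-group concentration”. Its numbers are not Ben's reckoning.

The flasks end at 3.97 % in spring, 11.4 % in dusk, 5.72 % in midnight and 4.71 % in summer, so dusk stands highest.

    first end groups + second end groups → links (k = 16.9 M⁻¹ h⁻¹, Ea = 60.0 kJ mol⁻¹)
    first end groups + second end groups → rings, rate k2*[first end groups] as long as [second end groups] is above zero (k = 0.0118 h⁻¹, Ea = 111 kJ mol⁻¹)
    crystals ⇌ links, rate k3*(cs3 - [links]) while solid is left; crystals form when [links] > cs3 (solubility = 1.20 mM, k = 58.7 h⁻¹)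
    links → over-reaction product (k = 0.0954 h⁻¹, Ea = 115 kJ mol⁻¹)
    (constants at 70 °C)

Ann's order holds between midnight and summer: midnight has 8.7 % left against 14 % in summer and ends 1 percentage point higher, inside the margin of 1.5 points. Her fixed cut does not hold there, for rings per part reacted come to 6.27 % in midnight and 5.48 % in summer. At Ben's clock, dusk's rings mean 11.1 h of exposure, above the floor of 6.00 h. Spring left until 30 h goes on from 18 % left at 20 h, so the extra time adds ln(1+kcfΔt)/(kc) = 1.29 h of exposure, with f that fraction and Δt the extra time. That is 1.3 points more rings, or 5.30 % in all. That neighbouring flask reads 5.43 %.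

The data come from a simulation for substances that don't exist, noise included.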